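**Plan**

1. Retrosynthesis: the interflavan bond C4 (upper unit)–C6 (lower unit) is cut first (Friedel–Crafts alkylation by a C4 benzylic cation). Ring C of each flavan unit is then cut at C3–C4 and at O1–C8a, which leads to one ring-A block, 4-(benzyloxy)-2-bromobenzyl bromide, and an aryl methyl ketone carrying ring B.
2. Enabling feature: C4a and C8a are neighbouring carbons of ring A, so the bromide offers an sp3 electrophile (C4) and an sp2 electrophile (C8a) in a 1,3-relationship. This matches the two nucleophilic ends, C3 and O1, of the ketone enolate O1–C2(ring B)=C3, and their union is a [3+3] annulation that closes ring C as a 4H-chromene (C2=C3 enol ether).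
3. Forward order: ring-A bromide (3 steps); annulation with the ring-B ketone gives each 4H-chromene (rings A and B preformed, ring C closed last); hydroboration gives the flavan-3-ols. The upper unit is then oxidised at C4, the lower unit is epimerised at C3, and the units are joined C4→C6 and debenzylated.
4. Stereochemistry: asymmetric hydroboration with enantiomeric isopinocampheylboranes sets C2/C3 of both units as 2,3-trans. Oxidation and LiBH(s-Bu)3 reduction turn the lower unit into 2,3-cis (2S,3S). The upper C4 is set in the coupling, the arene entering trans to the 3-OH (4α).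

Key step: step 5

Assumption: flavan numbering (O1, C2, C3, C4, C4a, C5–C8, C8a) is used for both units; the target is read as guibourtinidol-(4α→6)-ent-epifisetinidol (upper unit 2R,3S,4R all-trans, lower unit 2S,3S 2,3-cis); the sense of induction of the isopinocampheylboranes is assigned by analogy with 1-arylcycloalkenes, and the two reagents would be exchanged if it proved opposite.

**Route**

Step 1
Reactants: 1 2-bromo-4-hydroxybenzaldehyde
Product: 2 4-(benzyloxy)-2-bromobenzaldehyde
Conditions: benzyl bromide, K2CO3, DMF, rt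
Reagents that add atoms: benzyl bromide (BrCc1ccccc1)
Why: Williamson etherification, in which the phenoxide formed with K2CO3 displaces bromide from benzyl bromide while the aldehyde and the aryl bromide stay untouched.

Step 2
Reactants: 2 4-(benzyloxy)-2-bromobenzaldehyde
Product: 3 [4-(benzyloxy)-2-bromophenyl]methanol
Conditions: NaBH4, MeOH, 0 °C
Reagents that add atoms: none
Why: Borohydride reduction of the aldehyde to the benzylic alcohol; aryl bromide and benzyl ether are inert to NaBH4.

Step 3
Reactants: 3 [4-(benzyloxy)-2-bromophenyl]methanol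
Product: 4 4-(benzyloxy)-2-bromo-1-(bromomethyl)benzene
Conditions: PBr3, CH2Cl2, 0 °C
Reagents that add atoms: phosphorus tribromide (BrP(Br)Br)
Why: Conversion of an electron-rich benzylic alcohol into its bromide through the phosphite ester, which bromide displaces; the product should be used promptly because a 4-alkoxybenzyl bromide ionises easily.

Step 4
Reactants: 5 1-(3,4-dihydroxyphenyl)ethanone
Product: 6 1-[3,4-bis(benzyloxy)phenyl]ethanone
Conditions: benzyl bromide, K2CO3, DMF, 60 °C
Reagents that add atoms: benzyl bromide (BrCc1ccccc1)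
Why: Double Williamson etherification of the catechol; K2CO3 is too weak to enolise the methyl ketone, so only O-alkylation should occur.

Step 5
Reactants: 6 1-[3,4-bis(benzyloxy)phenyl]ethanone; 4 4-(benzyloxy)-2-bromo-1-(bromomethyl)benzene
Product: 8 7-(benzyloxy)-2-[3,4-bis(benzyloxy)phenyl]-4H-chromene, via bromoaryl propanone 7 (not isolated)
Conditions: LiN(SiMe3)2, THF, −78 °C; 4, −78 to 0 °C; then CuI (10 mol %), 1,10-phenanthroline (20 mol %), Cs2CO3, DMF, 110 °C, same flask
Reagents that add atoms: none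
Why: The preformed lithium enolate of 6 (O1–C2=C3) attacks the benzylic bromide of 4 in an SN2 alkylation and so makes C3–C4 (ketone 7); Cs2CO3 then regenerates the enolate, monovalent copper inserts into the C8a–Br bond, and C–O reductive elimination from the aryl copper enolate makes O1–C8a. The closest known reaction types are the copper-catalysed domino C-benzylation/O-arylation of β-keto esters with 2-bromobenzyl bromides to 4H-chromenes and the Ullmann-type intramolecular O-arylation of simple ketone enolates. Ring C closes as a six-membered ring by attack of the enolate oxygen on the aryl carbon C8a (6-exo at the arene, the enol double bond C2=C3 staying inside the ring), which completes a formal [3+3] annulation. No stereocentre is formed, because the product is the planar C2=C3 enol ether whose two faces are told apart only in step 6. The step needs mono-C-alkylation, which the stoichiometric lithium enolate at low temperature should secure before any further base is added, and O- instead of C-arylation, which the substrate secures because C-arylation at C3 would give a four-membered ring and because the Z-enolate, reached by equilibration through the ketone, holds O1 cis to C4.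

Step 6
Reactants: 8 7-(benzyloxy)-2-[3,4-bis(benzyloxy)phenyl]-4H-chromene
Product: 10 (2S,3R)-7-(benzyloxy)-2-[3,4-bis(benzyloxy)phenyl]chroman-3-ol, via flavanyl isopinocampheylborane 9 (not isolated)
Conditions: (IpcBH2)2·TMEDA [from (−)-α-pinene], BF3·OEt2, Et2O, 0 °C; then 8, −25 °C; then NaOH, H2O2, 0 °C to rt
Reagents that add atoms: hydrogen peroxide (OO)
Why: Asymmetric hydroboration of a trisubstituted enol ether with monoisopinocampheylborane: boron adds to C3 (β to O1, away from the aryl group) and hydrogen to C2 on the same face, and stereoretentive oxidation of C–B gives the 2,3-trans alcohol, the face being chosen by the reagent (the reagent from (+)-α-pinene gives (S)-carbinols from 1-arylcycloalkenes, so the (−)-α-pinene reagent should give 2S,3R here).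

Step 7
Reactants: 10 (2S,3R)-7-(benzyloxy)-2-[3,4-bis(benzyloxy)phenyl]chroman-3-ol
Product: 11 (2S)-7-(benzyloxy)-2-[3,4-bis(benzyloxy)phenyl]-2H-chromen-3(4H)-one
Conditions: Dess–Martin periodinane, CH2Cl2, rt
Reagents that add atoms: none
Why: Dess–Martin oxidation of the secondary alcohol under near-neutral conditions, as used for benzylated flavan-3-ols, which should leave the acidic C2–H (α to the ketone, benzylic, α to O1) unepimerised if the ketone is used at once.

Step 8
Reactants: 11 (2S)-7-(benzyloxy)-2-[3,4-bis(benzyloxy)phenyl]-2H-chromen-3(4H)-one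
Product: 12 (2S,3S)-7-(benzyloxy)-2-[3,4-bis(benzyloxy)phenyl]chroman-3-ol
Conditions: LiBH(s-Bu)3, LiBr, THF, −78 °C; then H2O
Reagents that add atoms: none
Why: Bulky-hydride reduction of the flavan-3-one: the hydride attacks C3 from the face opposite the pseudo-equatorial 2-aryl group, so the new 3-OH ends up cis to the aryl group (2S,3S), the known way from catechin-type to epicatechin-type benzyl ethers.

Step 9
Reactants: 13 1-[4-(benzyloxy)phenyl]ethanone; 4 4-(benzyloxy)-2-bromo-1-(bromomethyl)benzene
Product: 15 7-(benzyloxy)-2-[4-(benzyloxy)phenyl]-4H-chromene, via bromoaryl propanone 14 (not isolated)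
Conditions: LiN(SiMe3)2, THF, −78 °C; 4, −78 to 0 °C; then CuI (10 mol %), 1,10-phenanthroline (20 mol %), Cs2CO3, DMF, 110 °C, same flask
Reagents that add atoms: none
Why: The same annulation as in step 5 (enolate C-benzylation, then Ullmann-type enolate O-arylation) applied to the ring-B ketone of the upper unit; no stereocentre is formed.

Step 10
Reactants: 15 7-(benzyloxy)-2-[4-(benzyloxy)phenyl]-4H-chromene
Product: 17 (2R,3S)-7-(benzyloxy)-2-[4-(benzyloxy)phenyl]chroman-3-ol, via flavanyl isopinocampheylborane 16 (not isolated)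
Conditions: (IpcBH2)2·TMEDA [from (+)-α-pinene], BF3·OEt2, Et2O, 0 °C; then 15, −25 °C; then NaOH, H2O2, 0 °C to rt
Reagents that add atoms: hydrogen peroxide (OO)
Why: Asymmetric hydroboration as in step 6 with the enantiomeric reagent: syn addition of H–B with boron at C3 and stereoretentive oxidation should give the 2,3-trans alcohol of the natural 2R,3S series.

Step 11
Reactants: 17 (2R,3S)-7-(benzyloxy)-2-[4-(benzyloxy)phenyl]chroman-3-ol
Product: 18 (2R,3S,4S)-7-(benzyloxy)-2-[4-(benzyloxy)phenyl]-4-(2-ethoxyethoxy)chroman-3-ol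
Conditions: DDQ (2 equiv), 2-ethoxyethanol, CH2Cl2, rt
Reagents that add atoms: 2-ethoxyethanol (CCOCCO)
Why: Oxidative benzylic etherification known for benzylated flavan-3-ols: DDQ abstracts hydride from C4 (para to the 7-benzyloxy group, ortho to O1) and the alcohol traps the cation, expected cis to the 3-OH, a configuration that is lost again in step 12.

Step 12
Reactants: 18 (2R,3S,4S)-7-(benzyloxy)-2-[4-(benzyloxy)phenyl]-4-(2-ethoxyethoxy)chroman-3-ol; 12 (2S,3S)-7-(benzyloxy)-2-[3,4-bis(benzyloxy)phenyl]chroman-3-ol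
Product: 19 7,4'-di-O-benzylguibourtinidol-(4α→6)-7,3',4'-tri-O-benzyl-ent-epifisetinidol
Conditions: Me3SiOTf (0.2 equiv), 12 (3 equiv), CH2Cl2, −78 °C
Reagents that add atoms: none
Why: Friedel–Crafts alkylation: Lewis-acid ionisation of the C4 ether gives the C4 benzylic cation, which C6 of 12 (para to O1, ortho to the 7-benzyloxy group, less hindered than C8) should attack trans to the 3-OH of the 2,3-trans cation to give the 4α bond, while the excess of 12 suppresses self-condensation of 18.

Step 13
Reactants: 19 7,4'-di-O-benzylguibourtinidol-(4α→6)-7,3',4'-tri-O-benzyl-ent-epifisetinidol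
Product: 20 guibourtinidol-(4α→6)-ent-epifisetinidol (target)
Conditions: H2 (1 atm), Pd(OH)2 on carbon, THF/MeOH/H2O, rt
Reagents that add atoms: none
Why: Hydrogenolysis of the five benzyl ethers, the standard last step for benzylated flavan-3-ol dimers, under which the interflavan bond and the ring-C ether bonds survive.

**Compound list**

1 | 2-bromo-4-hydroxybenzaldehyde | O=Cc1ccc(O)cc1Br | starting material
2 | 4-(benzyloxy)-2-bromobenzaldehyde | O=Cc1ccc(OCc2ccccc2)cc1Br | intermediate
3 | [4-(benzyloxy)-2-bromophenyl]methanol | OCc1ccc(OCc2ccccc2)cc1Br | intermediate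
4 | 4-(benzyloxy)-2-bromo-1-(bromomethyl)benzene | BrCc1ccc(OCc2ccccc2)cc1Br | intermediate
5 | 1-(3,4-dihydroxyphenyl)ethanone | CC(=O)c1ccc(O)c(O)c1 | starting material
6 | 1-[3,4-bis(benzyloxy)phenyl]ethanone | CC(=O)c1ccc(OCc2ccccc2)c(OCc2ccccc2)c1 | intermediate
7 | 1-[3,4-bis(benzyloxy)phenyl]-3-[4-(benzyloxy)-2-bromophenyl]propan-1-one | O=C(CCc1ccc(OCc2ccccc2)cc1Br)c1ccc(OCc2ccccc2)c(OCc2ccccc2)c1 | intermediate
8 | 7-(benzyloxy)-2-[3,4-bis(benzyloxy)phenyl]-4H-chromene | c1cc2c(cc1OCc1ccccc1)OC(c1ccc(OCc3ccccc3)c(OCc3ccccc3)c1)=CC2 | intermediate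
9 | [(2R,3R)-7-(benzyloxy)-2-[3,4-bis(benzyloxy)phenyl]chroman-3-yl](isopinocampheyl)borane, Ipc from (−)-α-pinene | C[C@@H]1[C@@H](B[C@@H]3Cc4ccc(OCc5ccccc5)cc4O[C@H]3c3ccc(OCc4ccccc4)c(OCc4ccccc4)c3)C[C@H]2C[C@@H]1C2(C)C | intermediate
10 | (2S,3R)-7-(benzyloxy)-2-[3,4-bis(benzyloxy)phenyl]chroman-3-ol | c1cc2c(cc1OCc1ccccc1)O[C@@H](c1ccc(OCc3ccccc3)c(OCc3ccccc3)c1)[C@H](O)C2 | intermediate
11 | (2S)-7-(benzyloxy)-2-[3,4-bis(benzyloxy)phenyl]-2H-chromen-3(4H)-one | c1cc2c(cc1OCc1ccccc1)O[C@@H](c1ccc(OCc3ccccc3)c(OCc3ccccc3)c1)C(=O)C2 | intermediate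
12 | (2S,3S)-7-(benzyloxy)-2-[3,4-bis(benzyloxy)phenyl]chroman-3-ol | c1cc2c(cc1OCc1ccccc1)O[C@@H](c1ccc(OCc3ccccc3)c(OCc3ccccc3)c1)[C@@H](O)C2 | intermediate
13 | 1-[4-(benzyloxy)phenyl]ethanone | CC(=O)c1ccc(OCc2ccccc2)cc1 | starting material
14 | 3-[4-(benzyloxy)-2-bromophenyl]-1-[4-(benzyloxy)phenyl]propan-1-one | O=C(CCc1ccc(OCc2ccccc2)cc1Br)c1ccc(OCc2ccccc2)cc1 | intermediate
15 | 7-(benzyloxy)-2-[4-(benzyloxy)phenyl]-4H-chromene | c1cc2c(cc1OCc1ccccc1)OC(c1ccc(OCc3ccccc3)cc1)=CC2 | intermediate
16 | [(2S,3S)-7-(benzyloxy)-2-[4-(benzyloxy)phenyl]chroman-3-yl](isopinocampheyl)borane, Ipc from (+)-α-pinene | C[C@H]1[C@H](B[C@H]3Cc4ccc(OCc5ccccc5)cc4O[C@@H]3c3ccc(OCc4ccccc4)cc3)C[C@@H]2C[C@H]1C2(C)C | intermediate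
17 | (2R,3S)-7-(benzyloxy)-2-[4-(benzyloxy)phenyl]chroman-3-ol | c1cc2c(cc1OCc1ccccc1)O[C@H](c1ccc(OCc3ccccc3)cc1)[C@@H](O)C2 | intermediate
18 | (2R,3S,4S)-7-(benzyloxy)-2-[4-(benzyloxy)phenyl]-4-(2-ethoxyethoxy)chroman-3-ol | c1cc2c(cc1OCc1ccccc1)O[C@H](c1ccc(OCc3ccccc3)cc1)[C@@H](O)[C@H]2OCCOCC | intermediate
19 | 7,4'-di-O-benzylguibourtinidol-(4α→6)-7,3',4'-tri-O-benzyl-ent-epifisetinidol (upper unit 2,3-trans-3,4-trans, lower unit 2,3-cis, both 3-OH free) | O(Cc1ccccc1)c1ccc([C@H]2Oc3cc(OCc4ccccc4)ccc3[C@@H](c3cc4c(cc3OCc3ccccc3)O[C@@H](c3ccc(OCc5ccccc5)c(OCc5ccccc5)c3)[C@@H](O)C4)[C@@H]2O)cc1 | intermediate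
20 | (2R,3S,4R)-4-[(2S,3S)-2-(3,4-dihydroxyphenyl)-3,7-dihydroxychroman-6-yl]-2-(4-hydroxyphenyl)chroman-3,7-diol | Oc1ccc([C@H]2Oc3cc(O)ccc3[C@@H](c3cc4c(cc3O)O[C@@H](c3ccc(O)c(O)c3)[C@@H](O)C4)[C@@H]2O)cc1 | target

**Step count and risks**

Total step count: 13. Longest linear sequence: 9 steps (1, 2, 3, 5, 6, 7, 8, 12, 13).

Steps most likely to fail:

1. Step 5. The methyl ketone enolate may be benzylated twice, and C–O bond formation at copper may be slow for a non-stabilised enolate closing a six-membered ring, so that protodebromination of 7 takes over. The fallback sets out from 6 and 2 and comes back at 8. Claisen–Schmidt condensation of 6 with aldehyde 2 (KOH, EtOH) gives (E)-1-[3,4-bis(benzyloxy)phenyl]-3-[4-(benzyloxy)-2-bromophenyl]prop-2-en-1-one F1, which cannot be over-alkylated. Hydrogenation of the enone C=C with RhCl(PPh3)3 (H2, benzene/EtOH), which should spare the aryl bromide and the benzyl ethers, gives 7 as an isolated ketone. Ring closure is then done with zerovalent palladium (Pd2(dba)3, bis[2-(diphenylphosphino)phenyl] ether, Cs2CO3, toluene, 100 °C) to give 8.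

2. Step 6. Facial selectivity of the chiral borane on the benzo-fused enol ether may be poor, and the β-aryloxy borane 9 may undergo β-elimination with ring opening. The fallback sets out from 8 and comes back at 10. Hydroboration with BH3·SMe2 at 0 °C and mild oxidation with NaBO3 gives racemic trans-7-(benzyloxy)-2-[3,4-bis(benzyloxy)phenyl]chroman-3-ol F2. Esterification with (2S)-2-methoxy-2-phenylacetic acid (dicyclohexylcarbodiimide, 4-dimethylaminopyridine) and chromatographic separation of the two diastereomeric esters gives (2S,3R)-7-(benzyloxy)-2-[3,4-bis(benzyloxy)phenyl]chroman-3-yl (2S)-methoxy(phenyl)acetate F3. Saponification (LiOH, THF/H2O) returns 10.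

3. Step 12. Facial selectivity at the C4 cation may be poor (4β isomer), attack may occur at C8 of 12, and 18 may self-condense. The fallback sets out from 18 and comes back at 19. Acetylation (Ac2O, pyridine) gives (2R,3S,4S)-7-(benzyloxy)-2-[4-(benzyloxy)phenyl]-4-(2-ethoxyethoxy)chroman-3-yl acetate F4. Its Me3SiOTf-promoted coupling with 12 should proceed through an acetoxonium ion bridging C3 and C4, which blocks the face of the 3-oxygen and directs the arene trans (4α), giving the upper-unit 3-O-acetate of 19 F5. Methanolysis (K2CO3, MeOH/THF) returns 19.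

**Further compounds**

F1 | step 5 | (E)-1-[3,4-bis(benzyloxy)phenyl]-3-[4-(benzyloxy)-2-bromophenyl]prop-2-en-1-one | O=C(/C=C/c1ccc(OCc2ccccc2)cc1Br)c1ccc(OCc2ccccc2)c(OCc2ccccc2)c1
F2 | step 6 | racemic trans-7-(benzyloxy)-2-[3,4-bis(benzyloxy)phenyl]chroman-3-ol (2S,3R and 2R,3S) | c1cc2c(cc1OCc1ccccc1)O[C@@H](c1ccc(OCc3ccccc3)c(OCc3ccccc3)c1)[C@H](O)C2.c1cc2c(cc1OCc1ccccc1)O[C@H](c1ccc(OCc3ccccc3)c(OCc3ccccc3)c1)[C@@H](O)C2
F3 | step 6 | (2S,3R)-7-(benzyloxy)-2-[3,4-bis(benzyloxy)phenyl]chroman-3-yl (2S)-methoxy(phenyl)acetate | c1cc2c(cc1OCc1ccccc1)O[C@@H](c1ccc(OCc3ccccc3)c(OCc3ccccc3)c1)[C@H](OC(=O)[C@@H](OC)c1ccccc1)C2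
F4 | step 12 | (2R,3S,4S)-7-(benzyloxy)-2-[4-(benzyloxy)phenyl]-4-(2-ethoxyethoxy)chroman-3-yl acetate | c1cc2c(cc1OCc1ccccc1)O[C@H](c1ccc(OCc3ccccc3)cc1)[C@@H](OC(C)=O)[C@H]2OCCOCC
F5 | step 12 | upper-unit 3-O-acetate of 19 | O(Cc1ccccc1)c1ccc([C@H]2Oc3cc(OCc4ccccc4)ccc3[C@@H](c3cc4c(cc3OCc3ccccc3)O[C@@H](c3ccc(OCc5ccccc5)c(OCc5ccccc5)c3)[C@@H](O)C4)[C@@H]2OC(C)=O)cc1
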